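## Compound numbering (used unchanged throughout)

1 methyl 3,4-dihydroxy-5-methoxybenzoate
2 allyl bromide
3 methyl 3-hydroxy-5-methoxy-4-(prop-2-en-1-yloxy)benzoate
4 5-(chloromethyl)-1,2,3-trimethoxybenzene
5 methyl 3-methoxy-4-(prop-2-en-1-yloxy)-5-[(3,4,5-trimethoxyphenyl)methoxy]benzoate
6 vicinal diol from 5 (not isolated)
7 methyl 3-methoxy-4-(2-oxoethoxy)-5-[(3,4,5-trimethoxyphenyl)methoxy]benzoate
8 O-aryl oxocarbenium ion pair from 7 (not isolated)
9 (2R,3S)-3-formyl benzodioxane ester
10 (2R,3R)-3-hydroxymethyl benzodioxane ester
11 (2R,3R)-3-tosyloxymethyl benzodioxane ester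
12 (2R,3R)-3-methyl benzodioxane C7-methanol
13 (2R,3R)-3-methyl benzodioxane C7-carbaldehyde
14 triethyl phosphonoacetate
15 ethyl (E)-enoate
16 target

## Analysis of the target

The target is a 1,4-benzodioxane neolignan; with the heterocycle numbered O1, C2, C3, O4, C4a, C5 to C8, C8a, C2 carries a 3,4,5-trimethoxyphenyl group, C3 a methyl group, C5 a methoxy group and C7 an (E)-3-hydroxyprop-1-enyl chain. O4 therefore lies next to the methoxy-bearing C5 and para to the side chain, while O1 lies meta to it. C2 and C3 are the only stereocentres, both R, with aryl and methyl trans (diequatorial on the half-chair), which is also the more stable arrangement. The sensitive sites are the C2–O1 bond (a benzylic ether activated by a para-methoxyaryl ring, so it ionises in acid and would not survive hydrogenolysis), the allylic alcohol conjugated to an electron-rich ring, and the two oxygenated arenes. The synthesis is hard for two reasons: the two ring oxygens are inequivalent and must each receive the right carbon, and absolute configuration must be set at two carbons that carry no functional handle in the target, C3 bearing only a methyl. The strategy rests on a pairing of C2 and C3: C2–H is flanked by O1 and a para-methoxyphenyl ring, so removal of hydride gives a stabilised cation, and C3, if its methyl is carried at the formyl level, is the α-carbon of an aldehyde and can act as an enamine nucleophile. The C2–C3 bond can then be made inside a molecule that already holds both C–O bonds.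

## Retrosynthetic reasoning

16 from 15. The allylic alcohol is unveiled last by 1,2-reduction of the enoate 15, so that no free allylic alcohol has to pass through oxidising or sulfonylating steps.

15 from 13 and 14. The side-chain Cα=Cβ bond is cut. A stabilised phosphonate olefination of the aryl aldehyde 13 with 14 gives the E geometry reliably and adds the last two carbons.

13 from 12 from 11. The C7 aldehyde is traced to the benzylic alcohol 12. Both the C3 methyl and the C7 CH2OH of 12 are traced to C–O functions in 11 (primary tosylate and aryl ester), so one hydride operation serves both and the ester needs no separate step.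

11 from 10 from 9. The methyl group is traced through tosylate and primary alcohol to the formyl group of 9. This detour is the price for making C3 nucleophilic in the key step. The forward steps only touch the exocyclic carbon, so the ring stereocentres are not at risk once the aldehyde is reduced.

9 from 7 by way of 8. The C2–C3 bond is cut. Cutting either C–O bond instead would require telling the two oxygens apart and controlling configuration at a C–O bond at the same time. Cutting C2–C3 leaves two ordinary aryl alkyl ethers and puts the whole stereochemical problem into one ring-closing C–C bond formation. Forward, a quinone oxidant must take hydride from the benzylic CH2 of 7 to give cation 8, and a chiral secondary amine must turn the aldehyde into an enamine that closes the ring on C2. The ester on the catechol ring keeps that ring electron-poor, so the oxidant attacks only the trimethoxybenzyl group.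

7 from 5 by way of 6. The aldehyde is traced to a terminal alkene, cleaved oxidatively through diol 6 under buffered conditions. An acetal precursor was set aside because aryloxyacetaldehyde acetals need fairly strong acid for hydrolysis and the trimethoxybenzyl aryl ether of 5 is acid-labile.

5 from 3 and 4, and 3 from 1 and 2. Both ether bonds are cut. The order follows the acidity of the two phenols of 1. The hydroxyl para to the ester (future O4) is the more acidic and is alkylated first with 2. The remaining hydroxyl (future O1) then takes the benzyl group from 4. This settles the regiochemistry of the two ring oxygens before the ring exists.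

## Alternatives that were turned down

Alternative 1: The bonds O4–C3 and C2–C3 are cut around C3 in a three-component union. Forward, ethyl diazoacetate A1, the phenol methyl 3-bromo-4-hydroxy-5-methoxybenzoate A2 and 3,4,5-trimethoxybenzaldehyde A3 would be combined under Rh2(OAc)4 A4 and a chiral phosphoric acid. The carbene formed from A1 on A4 would be intercepted by the O–H of A2 as an oxonium ylide, and the chiral acid would direct aldol-type capture of that ylide by A3 to give the bromo hydroxy ester A5. The ring would then be closed in a separate intramolecular Ullmann-type C–O coupling of the benzylic alcohol with the aryl bromide.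
- For it: all three components are commercial, both stereocentres and two bonds arise in one step, and C3 carries an ester, which is less prone to epimerise than the aldehyde of 9. On convergence and on configurational stability at C3 this alternative is stronger than the chosen route.
- Against it: A2 is an acidic, 2,6-disubstituted phenol, so the 1,2-proton shift of the ylide (plain O–H insertion) should be fast, and the competing electrophile A3 is an electron-rich, weakly electrophilic aldehyde. The relative configuration must come out as the one diastereomer that maps onto trans. The ring is not formed in the key step, and the later C–O coupling works on a β-hydroxy ester that can undergo retro-aldol cleavage or elimination under base. The ester-to-methyl sequence is still needed, so the step count is no lower.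
- In comparison, the chosen strategy closes the ring and sets both centres in one event, needs no halogen handle, and has the thermodynamic preference for trans on its side.

Alternative 2: The C3–CH3 bond is traced to a cyclopropane. Forward, the enol ether methyl 5-methoxy-2-(3,4,5-trimethoxyphenyl)-1,4-benzodioxine-7-carboxylate A6 would be cyclopropanated in an enantioselective Simmons–Smith reaction with Et2Zn A7 and CH2I2 A8 in the presence of a chiral ligand, to give the cis-fused cyclopropane A9. Acid would then open the C2–CH2 bond to a C2 cation, which a hydride donor would reduce.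
- For it: the methyl carbon arrives at the right oxidation level, which saves the three-step formyl-to-methyl sequence. On this point it is stronger than the chosen route.
- Against it: A6 has no hydroxyl group to anchor the chiral carbenoid, and face selection on an aryl-substituted enol ether without such a handle is poorly supported. C2 is destroyed and rebuilt after the ring opening, and its configuration would depend on hydride approach relative to a small methyl group. The C2 cation can lose the C3 proton and return to a benzodioxine, erasing C3. A6 also needs several steps to make.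
- In comparison, the chosen strategy controls both centres in one cyclic transition state and does not re-ionise C2 afterwards.

Alternative 3: The bonds O1–C2 and O4–C3 are cut in a hetero-Diels–Alder sense. Forward, 3-methoxy-o-benzoquinone A10, generated in situ, would add across (E)-isoelemicin A11 under Cu(OTf)2 A12 bearing a chiral bis(oxazoline) ligand, to give the benzodioxane A13.
- For it: the complete trans core with the methyl in place would form in one step from two simple partners, with trans following from the E alkene. On step economy it is clearly the strongest of all four approaches.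
- Against it: A13 lacks the C7 carbon. C7 is para to O4 only, whereas C6 and C8 are each activated by two oxygens, so later substitution would go to the wrong positions. Placing the side-chain carbon on the quinone would make the orientation of the cycloaddition depend on small electronic differences between the two carbonyl oxygens. o-Quinones dimerise, and with electron-rich styrenes they can react stepwise through zwitterions (loss of alkene geometry) or at carbon (bicyclic diones, dihydrobenzofurans). Enantiocontrol with an unfunctionalised styrene is not established.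
- In comparison, the chosen strategy fixes the orientation of the two oxygens by the acidity difference in 1 before ring closure and carries the C7 carbon from the first step.

Key step: step 4

## Remarks before the steps

- Numbering: names keep the locants O1, C2 (aryl), C3, O4, C5 (OMe), C7 (side chain) even where the lowest-locant rule would number the ring the other way round.
- Sense of induction: the (2R,5R) enantiomer of the imidazolidinone is chosen from the usual shielding model (E-enamine, electrophile on the face away from the benzyl group). Should the first run show the opposite sense, the equally available (2S,5S) enantiomer is used without other change.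

## Route

Step 1
Reactants: 1 methyl 3,4-dihydroxy-5-methoxybenzoate; 2 allyl bromide
Product: 3 methyl 3-hydroxy-5-methoxy-4-(prop-2-en-1-yloxy)benzoate
Conditions: Li2CO3 (1.1 equiv), 2 (1.05 equiv), DMF, 45 °C
Reagents that add atoms: none
Why: Williamson ether synthesis under acidity control; the hydroxyl para to the ester is the more acidic, the weak base forms only that phenoxide, and the reactive allyl halide traps it at a temperature where the second hydroxyl stays protonated.

Step 2
Reactants: 3 methyl 3-hydroxy-5-methoxy-4-(prop-2-en-1-yloxy)benzoate; 4 5-(chloromethyl)-1,2,3-trimethoxybenzene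
Product: 5 methyl 3-methoxy-4-(prop-2-en-1-yloxy)-5-[(3,4,5-trimethoxyphenyl)methoxy]benzoate
Conditions: K2CO3 (2 equiv), 4 (1.2 equiv), DMF, 60 °C
Reagents that add atoms: none
Why: Williamson ether synthesis on the single remaining phenol with an activated benzylic chloride; the ester and the allyl ether are inert, and both ortho positions of the allyl ether are blocked against rearrangement.

Step 3
Reactants: 5 methyl 3-methoxy-4-(prop-2-en-1-yloxy)-5-[(3,4,5-trimethoxyphenyl)methoxy]benzoate
Product: 7 methyl 3-methoxy-4-(2-oxoethoxy)-5-[(3,4,5-trimethoxyphenyl)methoxy]benzoate, via vicinal diol 6 (not isolated)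
Conditions: OsO4 (2 mol%), NaIO4 (4 equiv), 2,6-lutidine (2 equiv), dioxane/H2O 3:1, rt
Reagents that add atoms: osmium tetroxide, O=[Os](=O)(=O)=O (catalytic carrier of the new oxygen atom); sodium periodate, [Na+].[O-]I(=O)(=O)=O (terminal oxidant)
Why: Lemieux–Johnson cleavage; catalytic dihydroxylation by OsO4 gives diol 6, which NaIO4 cleaves to the aldehyde and formaldehyde, under buffered near-neutral conditions that spare the acid-labile trimethoxybenzyl aryl ether.

Step 4
Reactants: 7 methyl 3-methoxy-4-(2-oxoethoxy)-5-[(3,4,5-trimethoxyphenyl)methoxy]benzoate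
Product: 9 methyl (2R,3S)-3-formyl-5-methoxy-2-(3,4,5-trimethoxyphenyl)-2,3-dihydro-1,4-benzodioxine-7-carboxylate, via oxocarbenium ion pair 8 (not isolated)
Conditions: DDQ (1.05 equiv), dry MeNO2, 0 °C; then (2R,5R)-5-benzyl-2-tert-butyl-3-methylimidazolidin-4-one·CF3CO2H (20 mol%), −25 °C
Reagents that add atoms: none
Why: Proposed new method: DDQ forms a charge-transfer complex with the trimethoxyphenyl ring, the only electron-rich arene because the other ring carries the ester, and takes hydride from its O-benzylic CH2 to give cation 8, which is both an O-aryl oxocarbenium ion and a para-methoxy-stabilised benzylic cation; the imidazolidinone then condenses with the aldehyde to an enamine whose nucleophilic carbon (future C3) adds to C2, and hydrolysis of the iminium ion releases 9 and the amine. The closest known reaction type is the intermolecular DDQ-mediated enantioselective α-alkylation of aldehydes with benzylic C–H donors under chiral secondary-amine catalysis; new here is its use as a ring closure onto an O-aryl oxocarbenium ion with an α-aryloxy aldehyde. The dioxane ring closes in a six-membered 6-(enolexo) mode that is endo-trig when counted on the C2=O1 oxocarbenium bond and exo-trig when counted on the quinone-methide canonical form, both favourable. C3 is set by the catalyst, whose benzyl group shields one face of the E-enamine so that C2 bonds to the other. C2 is set relative to C3 by a half-chair transition state with the trimethoxyphenyl group and the enamine unit pseudo-equatorial, which is the trans arrangement. C3 stays epimerisable through enol or enamine, but its equilibrium position is the same trans isomer, so epimerisation cannot harm the main pathway whereas it would turn any cis isomer into the enantiomeric trans series; the step therefore needs a diastereoselective closure, and C2, which cannot epimerise, carries the enantiomeric purity forward. The step also needs a chemoselective oxidant: 7 is oxidised before the amine is added so that DDQ does not meet the enamine, only a slight excess is used so that 9 is not dehydrogenated, and water is excluded because it would hydrolyse 8.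

Step 5
Reactants: 9 methyl (2R,3S)-3-formyl-5-methoxy-2-(3,4,5-trimethoxyphenyl)-2,3-dihydro-1,4-benzodioxine-7-carboxylate
Product: 10 methyl (2R,3R)-3-(hydroxymethyl)-5-methoxy-2-(3,4,5-trimethoxyphenyl)-2,3-dihydro-1,4-benzodioxine-7-carboxylate
Conditions: NaBH4 (1.5 equiv), MeOH/THF, −20 to 0 °C, on crude 9
Reagents that add atoms: none
Why: Chemoselective NaBH4 reduction of the aldehyde beside the aryl ester; carried out at once so that C3 is no longer epimerisable, and any cis isomer should be removable by chromatography or crystallisation at this stage (the descriptor at C3 changes to R only through the priority rules).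

Step 6
Reactants: 10 methyl (2R,3R)-3-(hydroxymethyl)-5-methoxy-2-(3,4,5-trimethoxyphenyl)-2,3-dihydro-1,4-benzodioxine-7-carboxylate
Product: 11 methyl (2R,3R)-5-methoxy-3-{[(4-methylphenyl)sulfonyloxy]methyl}-2-(3,4,5-trimethoxyphenyl)-2,3-dihydro-1,4-benzodioxine-7-carboxylate
Conditions: TsCl (1.5 equiv), Et3N (3 equiv), DMAP (cat.), CH2Cl2, 0 °C to rt
Reagents that add atoms: p-toluenesulfonyl chloride, Cc1ccc(cc1)S(Cl)(=O)=O
Why: Standard sulfonylation of an unhindered primary alcohol; no other nucleophilic group is present and the stereocentres are not involved.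

Step 7
Reactants: 11 methyl (2R,3R)-5-methoxy-3-{[(4-methylphenyl)sulfonyloxy]methyl}-2-(3,4,5-trimethoxyphenyl)-2,3-dihydro-1,4-benzodioxine-7-carboxylate
Product: 12 [(2R,3R)-5-methoxy-3-methyl-2-(3,4,5-trimethoxyphenyl)-2,3-dihydro-1,4-benzodioxin-7-yl]methanol
Conditions: LiEt3BH (5 equiv), THF, 0 °C to rt
Reagents that add atoms: none
Why: SN2 hydride displacement of the primary tosylate gives the C3 methyl group and the same reagent reduces the aryl methyl ester to the benzylic alcohol; the reacting carbon is exocyclic, so C2 and C3 keep their configuration.

Step 8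
Reactants: 12 [(2R,3R)-5-methoxy-3-methyl-2-(3,4,5-trimethoxyphenyl)-2,3-dihydro-1,4-benzodioxin-7-yl]methanol
Product: 13 (2R,3R)-5-methoxy-3-methyl-2-(3,4,5-trimethoxyphenyl)-2,3-dihydro-1,4-benzodioxine-7-carbaldehyde
Conditions: activated MnO2 (15 equiv), CH2Cl2, rt
Reagents that add atoms: none
Why: MnO2 oxidises the electron-rich benzylic alcohol selectively and stops at the aldehyde; the C2 benzylic ether C–H is not attacked under these conditions.

Step 9
Reactants: 13 (2R,3R)-5-methoxy-3-methyl-2-(3,4,5-trimethoxyphenyl)-2,3-dihydro-1,4-benzodioxine-7-carbaldehyde; 14 triethyl phosphonoacetate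
Product: 15 ethyl (2E)-3-[(2R,3R)-5-methoxy-3-methyl-2-(3,4,5-trimethoxyphenyl)-2,3-dihydro-1,4-benzodioxin-7-yl]prop-2-enoate
Conditions: 14 (1.5 equiv), NaH (1.4 equiv), THF, 0 °C to rt
Reagents that add atoms: none
Why: Horner–Wadsworth–Emmons olefination of a non-enolisable aryl aldehyde with a stabilised phosphonate carbanion, which gives the E alkene under thermodynamic control of the addition and elimination steps.

Step 10
Reactants: 15 ethyl (2E)-3-[(2R,3R)-5-methoxy-3-methyl-2-(3,4,5-trimethoxyphenyl)-2,3-dihydro-1,4-benzodioxin-7-yl]prop-2-enoate
Product: 16 (2E)-3-[(2R,3R)-5-methoxy-3-methyl-2-(3,4,5-trimethoxyphenyl)-2,3-dihydro-1,4-benzodioxin-7-yl]prop-2-en-1-ol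
Conditions: i-Bu2AlH (DIBAL-H, 3 equiv), CH2Cl2, −78 °C; aq. potassium sodium tartrate (KNaC4H4O6) work-up
Reagents that add atoms: none
Why: 1,2-Reduction of the conjugated ester by electrophilic i-Bu2AlH gives the allylic alcohol without touching the alkene, its geometry or the benzylic ether.

## Compound list

1 | methyl 3,4-dihydroxy-5-methoxybenzoate | COC(=O)c1cc(O)c(O)c(OC)c1 | starting material
2 | allyl bromide (3-bromoprop-1-ene) | C=CCBr | starting material
3 | methyl 3-hydroxy-5-methoxy-4-(prop-2-en-1-yloxy)benzoate | COC(=O)c1cc(O)c(OCC=C)c(OC)c1 | intermediate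
4 | 5-(chloromethyl)-1,2,3-trimethoxybenzene | COc1cc(CCl)cc(OC)c1OC | starting material
5 | methyl 3-methoxy-4-(prop-2-en-1-yloxy)-5-[(3,4,5-trimethoxyphenyl)methoxy]benzoate | COC(=O)c1cc(OC)c(OCC=C)c(OCc2cc(OC)c(OC)c(OC)c2)c1 | intermediate
6 | methyl 4-(2,3-dihydroxypropoxy)-3-methoxy-5-[(3,4,5-trimethoxyphenyl)methoxy]benzoate (racemic, not isolated) | COC(=O)c1cc(OC)c(OCC(O)CO)c(OCc2cc(OC)c(OC)c(OC)c2)c1 | intermediate
7 | methyl 3-methoxy-4-(2-oxoethoxy)-5-[(3,4,5-trimethoxyphenyl)methoxy]benzoate | COC(=O)c1cc(OC)c(OCC=O)c(OCc2cc(OC)c(OC)c(OC)c2)c1 | intermediate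
8 | [3-methoxy-5-(methoxycarbonyl)-2-(2-oxoethoxy)phenyl][(3,4,5-trimethoxyphenyl)methylidene]oxonium, ion pair with 2,3-dichloro-5,6-dicyano-4-hydroxyphenolate (not isolated) | COC(=O)c1cc(OC)c(OCC=O)c([O+]=Cc2cc(OC)c(OC)c(OC)c2)c1.[O-]c1c(Cl)c(Cl)c(O)c(C#N)c1C#N | intermediate
9 | methyl (2R,3S)-3-formyl-5-methoxy-2-(3,4,5-trimethoxyphenyl)-2,3-dihydro-1,4-benzodioxine-7-carboxylate (trans) | COc1cc([C@H]2Oc3cc(C(=O)OC)cc(OC)c3O[C@@H]2C=O)cc(OC)c1OC | intermediate
10 | methyl (2R,3R)-3-(hydroxymethyl)-5-methoxy-2-(3,4,5-trimethoxyphenyl)-2,3-dihydro-1,4-benzodioxine-7-carboxylate | COc1cc([C@H]2Oc3cc(C(=O)OC)cc(OC)c3O[C@@H]2CO)cc(OC)c1OC | intermediate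
11 | methyl (2R,3R)-5-methoxy-3-{[(4-methylphenyl)sulfonyloxy]methyl}-2-(3,4,5-trimethoxyphenyl)-2,3-dihydro-1,4-benzodioxine-7-carboxylate | COc1cc([C@H]2Oc3cc(C(=O)OC)cc(OC)c3O[C@@H]2COS(=O)(=O)c4ccc(C)cc4)cc(OC)c1OC | intermediate
12 | [(2R,3R)-5-methoxy-3-methyl-2-(3,4,5-trimethoxyphenyl)-2,3-dihydro-1,4-benzodioxin-7-yl]methanol | COc1cc([C@H]2Oc3cc(CO)cc(OC)c3O[C@@H]2C)cc(OC)c1OC | intermediate
13 | (2R,3R)-5-methoxy-3-methyl-2-(3,4,5-trimethoxyphenyl)-2,3-dihydro-1,4-benzodioxine-7-carbaldehyde | COc1cc([C@H]2Oc3cc(C=O)cc(OC)c3O[C@@H]2C)cc(OC)c1OC | intermediate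
14 | triethyl phosphonoacetate | CCOC(=O)CP(=O)(OCC)OCC | starting material
15 | ethyl (2E)-3-[(2R,3R)-5-methoxy-3-methyl-2-(3,4,5-trimethoxyphenyl)-2,3-dihydro-1,4-benzodioxin-7-yl]prop-2-enoate | COc1cc([C@H]2Oc3cc(/C=C/C(=O)OCC)cc(OC)c3O[C@@H]2C)cc(OC)c1OC | intermediate
16 | (2E)-3-[(2R,3R)-5-methoxy-3-methyl-2-(3,4,5-trimethoxyphenyl)-2,3-dihydro-1,4-benzodioxin-7-yl]prop-2-en-1-ol | COc1cc([C@H]2Oc3cc(/C=C/CO)cc(OC)c3O[C@@H]2C)cc(OC)c1OC | target

## Step count and least certain steps

Total: 10 steps. Longest linear sequence: 10 steps (1 to 16); 2, 4 and 14 enter as purchased reagents.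

**Step 4 (key step, new as a ring closure).** Four things can go wrong. Hydride abstraction may be slow, because O1 is an aryl ether oxygen on an ester-bearing ring and stabilises the cation less than an alkyl ether oxygen would, and because the central methoxy group of the trimethoxyphenyl ring is twisted out of conjugation. The cation may be hydrolysed by adventitious water or by the water released on enamine formation, which amounts to oxidative loss of the benzyl group. Residual oxidant may oxidise the enamine. Face selection at C2 in the closure may be poor; after equilibration at C3 this lowers the enantiomeric purity, not only the diastereomer ratio.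

Fallback by known chemistry, setting out from 1 and returning to the route at 12. A Mitsunobu reaction (PPh3, diisopropyl azodicarboxylate, THF) of the more acidic para hydroxyl of 1 with commercial (2S)-2-hydroxy-N-methoxy-N-methylpropanamide (C[C@H](O)C(=O)N(C)OC) should give, with inversion, methyl 3-hydroxy-5-methoxy-4-{[(2R)-1-[methoxy(methyl)amino]-1-oxopropan-2-yl]oxy}benzoate F1, which already holds the C3 configuration. Commercial 3,4,5-trimethoxyphenylmagnesium bromide (2.2 equiv, THF, −40 to −10 °C; the first equivalent deprotonates the phenol) should add to the N-methoxy-N-methylamide in preference to the aryl ester and give the ketone methyl 3-hydroxy-5-methoxy-4-{[(2R)-1-oxo-1-(3,4,5-trimethoxyphenyl)propan-2-yl]oxy}benzoate F2. NaBH4 in MeOH at −20 °C, applied at once to limit epimerisation of the α-aryloxy ketone, should give the benzylic alcohol methyl 3-hydroxy-4-{[(2R)-1-hydroxy-1-(3,4,5-trimethoxyphenyl)propan-2-yl]oxy}-5-methoxybenzoate F3 as a mixture of carbinol epimers. Acid (Amberlyst 15 or CF3CO2H, CH2Cl2) ionises the carbinol to the para-methoxy-stabilised cation, and the neighbouring phenol closes the ring reversibly to the more stable trans isomer, methyl (2R,3R)-5-methoxy-3-methyl-2-(3,4,5-trimethoxyphenyl)-2,3-dihydro-1,4-benzodioxine-7-carboxylate F4. LiAlH4 in THF at 0 °C then reduces the ester to 12. Here C3 comes from the lactic acid pool and C2 from thermodynamic control.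

**Step 1.** Regioselection may be incomplete, or double alkylation may occur, if the second phenol is deprotonated under the reaction conditions. The fallback runs from 1 to 5 with inverted logic: the dianion of 1 (NaH, 2.2 equiv, DMSO) reacts with one equivalent of 4 at its more basic, more nucleophilic phenoxide, the one meta to the ester, to give methyl 4-hydroxy-3-methoxy-5-[(3,4,5-trimethoxyphenyl)methoxy]benzoate F5, and the remaining para hydroxyl is then allylated with 2 and K2CO3 in DMF to give 5.

**Step 3.** Over-oxidation of the aldehyde, hydrate formation and loss of the sensitive aryloxyacetaldehyde on isolation are the likely problems. The fallback runs from 1 to 7 without alkene cleavage. Selective alkylation of the para hydroxyl of 1 with 2-bromoethanol (Li2CO3, DMF) gives methyl 3-hydroxy-4-(2-hydroxyethoxy)-5-methoxybenzoate F6. Phenol-selective benzylation with 4 (K2CO3, DMF) gives methyl 4-(2-hydroxyethoxy)-3-methoxy-5-[(3,4,5-trimethoxyphenyl)methoxy]benzoate F7. Dess–Martin periodinane (NaHCO3, CH2Cl2) oxidises the primary alcohol to 7.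

**Step 7.** Base-induced elimination toward an exocyclic enol ether, attack of hydride at sulfur with return to the alcohol, or incomplete ester reduction may compete. The fallback runs from 10 to 12 by a radical path instead of hydride displacement. Appel iodination (I2, PPh3, imidazole, CH2Cl2) gives methyl (2R,3S)-3-(iodomethyl)-5-methoxy-2-(3,4,5-trimethoxyphenyl)-2,3-dihydro-1,4-benzodioxine-7-carboxylate F8. Bu3SnH and AIBN in toluene at 80 °C remove iodine by a radical chain to give the methyl ester F4 described under step 4. LiAlH4 in THF at 0 °C gives 12.

## Further compounds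

F1 | step 4 | methyl 3-hydroxy-5-methoxy-4-{[(2R)-1-[methoxy(methyl)amino]-1-oxopropan-2-yl]oxy}benzoate | C[C@@H](Oc1c(O)cc(C(=O)OC)cc1OC)C(=O)N(C)OC
F2 | step 4 | methyl 3-hydroxy-5-methoxy-4-{[(2R)-1-oxo-1-(3,4,5-trimethoxyphenyl)propan-2-yl]oxy}benzoate | C[C@@H](Oc1c(O)cc(C(=O)OC)cc1OC)C(=O)c1cc(OC)c(OC)c(OC)c1
F3 | step 4 | methyl 3-hydroxy-4-{[(2R)-1-hydroxy-1-(3,4,5-trimethoxyphenyl)propan-2-yl]oxy}-5-methoxybenzoate (both carbinol epimers) | C[C@@H](Oc1c(O)cc(C(=O)OC)cc1OC)C(O)c1cc(OC)c(OC)c(OC)c1
F4 | step 4 | methyl (2R,3R)-5-methoxy-3-methyl-2-(3,4,5-trimethoxyphenyl)-2,3-dihydro-1,4-benzodioxine-7-carboxylate | COc1cc([C@H]2Oc3cc(C(=O)OC)cc(OC)c3O[C@@H]2C)cc(OC)c1OC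
F5 | step 1 | methyl 4-hydroxy-3-methoxy-5-[(3,4,5-trimethoxyphenyl)methoxy]benzoate | COC(=O)c1cc(OC)c(O)c(OCc2cc(OC)c(OC)c(OC)c2)c1
F6 | step 3 | methyl 3-hydroxy-4-(2-hydroxyethoxy)-5-methoxybenzoate | COC(=O)c1cc(O)c(OCCO)c(OC)c1
F7 | step 3 | methyl 4-(2-hydroxyethoxy)-3-methoxy-5-[(3,4,5-trimethoxyphenyl)methoxy]benzoate | COC(=O)c1cc(OC)c(OCCO)c(OCc2cc(OC)c(OC)c(OC)c2)c1
F8 | step 7 | methyl (2R,3S)-3-(iodomethyl)-5-methoxy-2-(3,4,5-trimethoxyphenyl)-2,3-dihydro-1,4-benzodioxine-7-carboxylate | COc1cc([C@H]2Oc3cc(C(=O)OC)cc(OC)c3O[C@@H]2CI)cc(OC)c1OC
A1 | alternative 1 | ethyl diazoacetate | CCOC(=O)C=[N+]=[N-]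
A2 | alternative 1 | methyl 3-bromo-4-hydroxy-5-methoxybenzoate | COC(=O)c1cc(Br)c(O)c(OC)c1
A3 | alternative 1 | 3,4,5-trimethoxybenzaldehyde | COc1cc(C=O)cc(OC)c1OC
A4 | alternative 1 | Rh2(OAc)4, dirhodium tetraacetate | CC(=O)[O-].CC(=O)[O-].CC(=O)[O-].CC(=O)[O-].[Rh+2].[Rh+2]
A5 | alternative 1 | ethyl (2S,3R)-2-(2-bromo-6-methoxy-4-methoxycarbonylphenoxy)-3-hydroxy-3-(3,4,5-trimethoxyphenyl)propanoate | COc1cc([C@@H](O)[C@H](Oc2c(Br)cc(C(=O)OC)cc2OC)C(=O)OCC)cc(OC)c1OC
A6 | alternative 2 | methyl 5-methoxy-2-(3,4,5-trimethoxyphenyl)-1,4-benzodioxine-7-carboxylate | COc1cc(C2=COc3c(OC)cc(C(=O)OC)cc3O2)cc(OC)c1OC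
A7 | alternative 2 | diethylzinc, Et2Zn | CC[Zn]CC
A8 | alternative 2 | diiodomethane | ICI
A9 | alternative 2 | cyclopropane-fused benzodioxane methyl ester (cyclopropa[b][1,4]benzodioxine core) with cis ring fusion, the trimethoxyphenyl group on the fusion carbon that becomes C2 and the cyclopropane CH2 on the face where the C3 methyl ends up | COc1cc([C@]23C[C@H]2Oc2c(OC)cc(C(=O)OC)cc2O3)cc(OC)c1OC
A10 | alternative 3 | 3-methoxy-o-benzoquinone (3-methoxycyclohexa-3,5-diene-1,2-dione) | COC1=CC=CC(=O)C1=O
A11 | alternative 3 | (E)-isoelemicin, 1,2,3-trimethoxy-5-[(1E)-prop-1-en-1-yl]benzene | COc1cc(/C=C/C)cc(OC)c1OC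
A12 | alternative 3 | Cu(OTf)2, copper bis(trifluoromethanesulfonate) | [Cu+2].[O-]S(=O)(=O)C(F)(F)F.[O-]S(=O)(=O)C(F)(F)F
A13 | alternative 3 | (2R,3R)-5-methoxy-3-methyl-2-(3,4,5-trimethoxyphenyl)-2,3-dihydro-1,4-benzodioxine | COc1cc([C@H]2Oc3cccc(OC)c3O[C@@H]2C)cc(OC)c1OC
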